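**Retrosynthetic overview**
1. Target 17 ⇐ enol angelate 15: the C2–O bond is made last by anti-Markovnikov syn-hydration of the C2=C3 enol ester, which sets C2 and C3. The C3–O ester bond comes from O-acylation of the C3 enolate of ketone 9 with angelic anhydride 10.
2. Butenolide (C15 carbonyl) ⇐ 3-substituted furan by singlet-oxygen oxidation and NaBH4; the furan carries the side chain through the base steps.
3. C4 (CH2OH equatorial, CH3 axial) ⇐ keto aldehyde 6: retro-Claisen loss of C19, then formaldehyde enters from the opposite face, which inverts C4.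
4. Furan diol 5 ⇐ andrographolide 1 by acetylation, SN2′ hydride reduction and iBu2AlH reduction.
5. Ring order: rings A and B with C5, C9 and C10 are bought in 1; the furan ring is formed in step 3 and re-oxidised to the butenolide in step 7; no carbocycle is built.

Assumption: 1 and 10 are bought; locants are labdane numbers, α means the face of the C10 methyl (C20) and β the face of H5 and H9, and every compound keeps the 5β-H, 9β-H, 10α-CH3 decalin of 1.

**Step 1**
Reactants: 1 andrographolide
Product: 2 3,14,19-tri-O-acetylandrographolide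
Conditions: Ac2O (6 equiv), pyridine, 0 → 23 °C
Reagents that add atoms: acetic anhydride CC(=O)OC(C)=O
Why: Plain O-acetylation of all three hydroxyls turns the 14-OH into the leaving group for step 2 and masks the 3,19-diol, with no stereocentre touched.

**Step 2**
Reactants: 2 3,14,19-tri-O-acetylandrographolide
Product: 3 3,19-di-O-acetyl-14-deoxyandrographolide (3α,19-diacetoxylabda-8(17),13-dien-16,15-olide)
Conditions: NaBH4 (1.0 equiv), THF–MeOH (4:1), −20 → 0 °C
Reagents that add atoms: none
Why: Conjugate hydride addition at C12 of the alkylidene lactone followed by E1cB loss of the 14-acetate (SN2′-type allylic reduction) moves the alkene to C13=C14; the C14 stereocentre is removed and none is created.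

**Step 3**
Reactants: 3 3,19-di-O-acetyl-14-deoxyandrographolide
Product: 5 furan diol 15,16-epoxylabda-8(17),13(16),14-triene-3α,19-diol, via lactol 4 (not isolated)
Conditions: iBu2AlH (7 equiv), CH2Cl2, −78 → −20 °C; aq KNaC4H4O6; then 1 M HCl, THF, 0 °C, 10 min
Reagents that add atoms: none
Why: iBu2AlH reduces the butenolide carbonyl to the lactol, which loses water on acidic work-up to give the aromatic furan, and the same reagent cleaves both acetates by ester reduction.

**Step 4**
Reactants: 5 furan diol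
Product: 6 keto aldehyde 3-oxo-15,16-epoxylabda-8(17),13(16),14-trien-19-al (CHO axial, α)
Conditions: Dess–Martin periodinane (2.5 equiv), NaHCO3, CH2Cl2, 0 → 23 °C
Reagents that add atoms: none
Why: Dess–Martin oxidation converts the secondary C3 and primary C19 alcohols into a β-keto aldehyde that cannot enolise at C4, and it leaves the furan and the exocyclic alkene alone.

**Step 5**
Reactants: 6 keto aldehyde
Product: 9 TES ketone 4β-(triethylsilyloxymethyl)-4α-methyl-15,16-epoxylabda-8(17),13(16),14-trien-3-one, via Li enolate 7 (not isolated), via Li aldolate 8 (not isolated)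
Conditions: LiOMe (1.05 equiv), THF, −78 → 0 °C; CH2O gas (from paraformaldehyde, 160 °C), −78 °C; TESCl, imidazole, −78 → 0 °C
Reagents that add atoms: formaldehyde C=O; chlorotriethylsilane CC[Si](Cl)(CC)CC
Why: Methoxide adds to the aldehyde and retro-Claisen cleavage expels C19 as methyl formate, leaving the regiodefined C3–C4 enolate under aprotic conditions; formaldehyde then adds at C4 from the β face, anti to the axial C10 methyl (Stork-type enolate hydroxymethylation), so the new CH2O group is equatorial and C4 is inverted, and silylation of the aldolate blocks retro-aldol.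

**Step 6**
Reactants: 9 TES ketone; 10 angelic anhydride
Product: 12 enol angelate 3-angeloyloxy-18-(triethylsilyloxy)-15,16-epoxylabda-2,8(17),13(16),14-tetraene, via K enolate 11 (not isolated)
Conditions: KN(SiMe3)2 (1.1 equiv), THF, −78 °C; then 10 (1.3 equiv), −78 → −40 °C
Reagents that add atoms: none
Why: The ketone can enolise only toward C2, and O-acylation of the potassium enolate by the anhydride (enol ester formation) makes the C3–O angelate bond at an sp2 oxygen, where the C4 quaternary centre hardly hinders it, while the cold conditions keep the Z alkene.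

**Step 7**
Reactants: 12 enol angelate
Product: 15 butenolide enol angelate 3-angeloyloxy-18-(triethylsilyloxy)labda-2,8(17),13-trien-15,16-olide, via endoperoxide 13 (not isolated), via hydroxybutenolide 14 (not isolated)
Conditions: O2, 5,10,15,20-tetraphenylporphyrin (1 mol %), iPr2NEt (5 equiv), CH2Cl2, hν (white LEDs), −78 °C; then NaBH4, EtOH, −40 → 0 °C; then aq citric acid (pH 4)
Reagents that add atoms: dioxygen O=O
Why: Singlet-oxygen [4+2] cycloaddition to the furan, amine-directed fragmentation of the endoperoxide at the less hindered C15–H (Kornblum–DeLaMare type) and NaBH4 reduction of the ring-opened C16 aldehyde with relactonisation give the butenolide with the carbonyl at C15, the furan reacting far faster with singlet oxygen than any alkene present.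

**Step 8**
Reactants: 15 butenolide enol angelate
Product: 17 target 3α-angeloyloxy-2β,18-dihydroxylabda-8(17),13-dien-15,16-olide (CNP0335424.2), via TES ether 16 (not isolated)
Conditions: 9-mesityl-10-methylacridinium tetrafluoroborate (5 mol %), 2-phenylmalononitrile (0.5 equiv), H2O (30 equiv), MeCN, 450 nm LEDs, N2, 23 °C; then 1 M aq HCl, THF, 23 °C
Reagents that add atoms: water O
Why: Proposed new method: photoredox anti-Markovnikov hydration of an enol ester, in which the excited acridinium oxidises only the C2=C3 enol ester (estimated near +2.0 V vs SCE, against about +2.5 V for the 1,1-disubstituted alkene and higher for the angelate and butenolide), water adds to C2 of the radical cation from the β face because the α face is blocked by the axial C10 and C4 methyls, and the resulting α-acyloxy radical at C3 takes a hydrogen atom axially (β) from 2-phenylmalononitrile, giving the trans-diequatorial 2β-OH/3α-OAng pair; the closest known chemistry is acridinium/H-atom-donor anti-Markovnikov hydroetherification, hydroacyloxylation and hydration of styrenes and trisubstituted alkenes, together with anodic β-functionalisation of enol ethers, and the dilute acid then removes the TES group.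

**Compound list**
1 | andrographolide, (12E,14S)-3α,14,19-trihydroxylabda-8(17),12-dien-16,15-olide | C=C1CC[C@H]2[C@@](C)(CC[C@@H](O)[C@@]2(C)CO)[C@@H]1C/C=C1/C(=O)OC[C@H]1O | starting material
2 | 3,14,19-tri-O-acetylandrographolide | C=C1CC[C@H]2[C@@](C)(CC[C@@H](OC(C)=O)[C@@]2(C)COC(C)=O)[C@@H]1C/C=C1/C(=O)OC[C@H]1OC(C)=O | intermediate
3 | 3,19-di-O-acetyl-14-deoxyandrographolide (α-substituted butenolide, 13-ene) | C=C1CC[C@H]2[C@@](C)(CC[C@@H](OC(C)=O)[C@@]2(C)COC(C)=O)[C@@H]1CCC1=CCOC1=O | intermediate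
4 | lactol, 16-hydroxy-15,16-epoxylabda-8(17),13-diene-3α,19-diol (C16 epimers) | C=C1CC[C@H]2[C@@](C)(CC[C@@H](O)[C@@]2(C)CO)[C@@H]1CCC1=CCOC1O | intermediate
5 | furan diol, 15,16-epoxylabda-8(17),13(16),14-triene-3α,19-diol | C=C1CC[C@H]2[C@@](C)(CC[C@@H](O)[C@@]2(C)CO)[C@@H]1CCc1ccoc1 | intermediate
6 | keto aldehyde, 3-oxo-15,16-epoxylabda-8(17),13(16),14-trien-19-al (4α-CHO, 4β-CH3) | C=C1CC[C@H]2[C@@](C)(CCC(=O)[C@@]2(C)C=O)[C@@H]1CCc1ccoc1 | intermediate
7 | Li enolate, lithium 19-nor-15,16-epoxylabda-3,8(17),13(16),14-tetraen-3-olate | C=C1CC[C@H]2[C@@](C)(CCC([O-])=C2C)[C@@H]1CCc1ccoc1.[Li+] | intermediate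
8 | Li aldolate, lithium alkoxide of the 4β-hydroxymethyl-4α-methyl 3-ketone | C=C1CC[C@H]2[C@@](C)(CCC(=O)[C@]2(C)C[O-])[C@@H]1CCc1ccoc1.[Li+] | intermediate
9 | TES ketone, 4β-(triethylsilyloxymethyl)-4α-methyl-15,16-epoxylabda-8(17),13(16),14-trien-3-one (new CH2O carbon is C18; the retained methyl is now C19) | C=C1CC[C@H]2[C@@](C)(CCC(=O)[C@]2(C)CO[Si](CC)(CC)CC)[C@@H]1CCc1ccoc1 | intermediate
10 | angelic anhydride, (Z)-2-methylbut-2-enoic anhydride | C/C=C(/C)C(=O)OC(=O)/C(C)=C\C | starting material
11 | K enolate of 9 (C2=C3) | C=C1CC[C@H]2[C@@](C)(CC=C([O-])[C@]2(C)CO[Si](CC)(CC)CC)[C@@H]1CCc1ccoc1.[K+] | intermediate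
12 | enol angelate, 3-angeloyloxy-18-(triethylsilyloxy)-15,16-epoxylabda-2,8(17),13(16),14-tetraene | C=C1CC[C@H]2[C@@](C)(CC=C(OC(=O)/C(C)=C\C)[C@]2(C)CO[Si](CC)(CC)CC)[C@@H]1CCc1ccoc1 | intermediate
13 | endoperoxide of the furan of 12 (2,3,7-trioxabicyclo[2.2.1]hept-5-ene) | C=C1CC[C@H]2[C@@](C)(CC=C(OC(=O)/C(C)=C\C)[C@]2(C)CO[Si](CC)(CC)CC)[C@@H]1CCC1=CC2OOC1O2 | intermediate
14 | hydroxybutenolide, 3-angeloyloxy-16-hydroxy-18-(triethylsilyloxy)labda-2,8(17),13-trien-15,16-olide (C16 epimers) | C=C1CC[C@H]2[C@@](C)(CC=C(OC(=O)/C(C)=C\C)[C@]2(C)CO[Si](CC)(CC)CC)[C@@H]1CCC1=CC(=O)OC1O | intermediate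
15 | butenolide enol angelate, 3-angeloyloxy-18-(triethylsilyloxy)labda-2,8(17),13-trien-15,16-olide | C=C1CC[C@H]2[C@@](C)(CC=C(OC(=O)/C(C)=C\C)[C@]2(C)CO[Si](CC)(CC)CC)[C@@H]1CCC1=CC(=O)OC1 | intermediate
16 | TES ether of the target, 3α-angeloyloxy-2β-hydroxy-18-(triethylsilyloxy)labda-8(17),13-dien-15,16-olide | C=C1CC[C@H]2[C@@](C)(C[C@H](O)[C@@H](OC(=O)/C(C)=C\C)[C@]2(C)CO[Si](CC)(CC)CC)[C@@H]1CCC1=CC(=O)OC1 | intermediate
17 | CNP0335424.2, 3α-angeloyloxy-2β,18-dihydroxylabda-8(17),13-dien-15,16-olide | C=C1CC[C@H]2[C@@](C)(C[C@H](O)[C@@H](OC(=O)/C(C)=C\C)[C@]2(C)CO)[C@@H]1CCC1=CC(=O)OC1 | target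

**Totals**
Total step count: 8. Longest linear sequence: 8 steps (1 → 17).

**Steps most likely to fail**

Step 5 (retro-Claisen, hydroxymethylation, silylation in one flask). Risks are scrambling of the enolate, O-formylation by methyl formate, over-addition of formaldehyde and incomplete facial control. The fallback sets out from 6 and comes back at 9. K2CO3 in MeOH deformylates 6 to the 19-nor ketone F1 with the 4β-methyl equatorial. TMSCl, NaI and Et3N in MeCN give the more substituted silyl enol ether F2, which is separated from its C2 isomer. A Mukaiyama aldol with aqueous formaldehyde and Sc(OTf)3 gives the 18-hydroxy ketone F3 with the same β-face selectivity, and TESCl with imidazole returns 9.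

Step 7 (one-pot photooxygenation and reduction beside an enol ester). Risks are cleavage of the enol angelate by NaBH4/EtOH and loss of the TES group on acidification. The fallback sets out from 12 and comes back at 16. The photooxygenation is run alone and hydroxybutenolide 14 is isolated. The hydration of step 8 is then done on 14 to give the 2β-hydroxy-3α-angelate hydroxybutenolide F4, so that no enol ester meets hydride. NaBH4 and pH 4 work-up then give 16, and dilute acid gives 17.

Step 8 (the new hydration). Risks are that the enol ester lies beyond the oxidising power of the catalyst, that the radical cation loses its acyl group or is attacked by the ester carbonyl, or that the enol ester simply hydrolyses. The fallback uses known chemistry, sets out from 9 and comes back at 17.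
- KN(SiMe3)2 and then 2-(phenylsulfonyl)-3-phenyloxaziridine hydroxylate the enolate from the β face to give the 2β-hydroxy ketone F5.
- TESCl with imidazole gives the bis-silyl ketone F6.
- NaBH4 delivers hydride axially to give the 3α-alcohol F7.
- LiN(SiMe3)2 and then 10 at −78 °C acylate the alkoxide to give the 3α-angelate F8.
- Photooxygenation as in step 7 goes through endoperoxide F9 to hydroxybutenolide F10, and NaBH4 gives the bis-silyl butenolide F11.
- HF·pyridine in THF removes both silyl groups to give 17.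

**Further compounds**
F1 | step 5 | 19-nor ketone, 4β-methyl-19-nor-15,16-epoxylabda-8(17),13(16),14-trien-3-one | C=C1CC[C@H]2[C@@](C)(CCC(=O)[C@@H]2C)[C@@H]1CCc1ccoc1
F2 | step 5 | silyl enol ether, 3-(trimethylsilyloxy)-19-nor-15,16-epoxylabda-3,8(17),13(16),14-tetraene | C=C1CC[C@H]2[C@@](C)(CCC(O[Si](C)(C)C)=C2C)[C@@H]1CCc1ccoc1
F3 | step 5 | 18-hydroxy ketone, 4β-hydroxymethyl-4α-methyl-15,16-epoxylabda-8(17),13(16),14-trien-3-one | C=C1CC[C@H]2[C@@](C)(CCC(=O)[C@]2(C)CO)[C@@H]1CCc1ccoc1
F4 | step 7 | 3α-angeloyloxy-2β,16-dihydroxy-18-(triethylsilyloxy)labda-8(17),13-dien-15,16-olide | C=C1CC[C@H]2[C@@](C)(C[C@H](O)[C@@H](OC(=O)/C(C)=C\C)[C@]2(C)CO[Si](CC)(CC)CC)[C@@H]1CCC1=CC(=O)OC1O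
F5 | step 8 | 2β-hydroxy-18-(triethylsilyloxy)-15,16-epoxylabda-8(17),13(16),14-trien-3-one | C=C1CC[C@H]2[C@@](C)(C[C@H](O)C(=O)[C@]2(C)CO[Si](CC)(CC)CC)[C@@H]1CCc1ccoc1
F6 | step 8 | 2β,18-bis(triethylsilyloxy)-15,16-epoxylabda-8(17),13(16),14-trien-3-one | C=C1CC[C@H]2[C@@](C)(C[C@H](O[Si](CC)(CC)CC)C(=O)[C@]2(C)CO[Si](CC)(CC)CC)[C@@H]1CCc1ccoc1
F7 | step 8 | 2β,18-bis(triethylsilyloxy)-15,16-epoxylabda-8(17),13(16),14-trien-3α-ol | C=C1CC[C@H]2[C@@](C)(C[C@H](O[Si](CC)(CC)CC)[C@@H](O)[C@]2(C)CO[Si](CC)(CC)CC)[C@@H]1CCc1ccoc1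
F8 | step 8 | 3α-angeloyloxy-2β,18-bis(triethylsilyloxy)-15,16-epoxylabda-8(17),13(16),14-triene | C=C1CC[C@H]2[C@@](C)(C[C@H](O[Si](CC)(CC)CC)[C@@H](OC(=O)/C(C)=C\C)[C@]2(C)CO[Si](CC)(CC)CC)[C@@H]1CCc1ccoc1
F9 | step 8 | endoperoxide of the furan of F8 | C=C1CC[C@H]2[C@@](C)(C[C@H](O[Si](CC)(CC)CC)[C@@H](OC(=O)/C(C)=C\C)[C@]2(C)CO[Si](CC)(CC)CC)[C@@H]1CCC1=CC2OOC1O2
F10 | step 8 | 3α-angeloyloxy-16-hydroxy-2β,18-bis(triethylsilyloxy)labda-8(17),13-dien-15,16-olide | C=C1CC[C@H]2[C@@](C)(C[C@H](O[Si](CC)(CC)CC)[C@@H](OC(=O)/C(C)=C\C)[C@]2(C)CO[Si](CC)(CC)CC)[C@@H]1CCC1=CC(=O)OC1O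
F11 | step 8 | 3α-angeloyloxy-2β,18-bis(triethylsilyloxy)labda-8(17),13-dien-15,16-olide | C=C1CC[C@H]2[C@@](C)(C[C@H](O[Si](CC)(CC)CC)[C@@H](OC(=O)/C(C)=C\C)[C@]2(C)CO[Si](CC)(CC)CC)[C@@H]1CCC1=CC(=O)OC1
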